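The route rests on cutting the ten-membered carbocycle at C2–C3. C3 is allylic to the E C4=C5 alkene, so a phenylsulfonyl group there gives a stabilised carbanion; C2 is a primary carbon beside the C1 methoxy carbon and can carry iodide; the cis-fused C6–O–C12 γ-lactone bends the chain so that the two ends meet. One intramolecular C-alkylation then closes the carbocycle with the E alkene and all six stereocentres of the bicyclic core already in place. Its precursor is the seco lactone with a C3 allyl sulfone, a C2 iodide, a C8 silyl ether and C9 masked as a 1,3-dithiane, which is built in before the C7–C8 aldol and avoids a late, hindered ketalisation.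

Key step: step 18

Remark on the chemistry: atoms carry germacranolide numbers (C1 = CH–OMe, C2, C3, C4(Me)=C5, C6–O–C12(=O) lactone through C7 and C11(Me), C8–O-acyl, C9 ketone carbon, C10(Me)); the ester acid is the (2S,3R), cis-dimethyl epoxy acid read from the target SMILES, and (+)-Ipc2BOMe is taken as the enantiomer made from (−)-α-pinene.

Step 1
Reactants: 1 (tert-butyldimethylsilyloxy)acetaldehyde; 2 trans-2-butene
Product: 4 (2R,3R)-1-(tert-butyldimethylsilyloxy)-3-methylpent-4-en-2-ol, via (E)-crotylbis(isopinocampheyl)borane 3 (not isolated)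
Conditions: 2, KOt-Bu, n-BuLi, THF, −78 → −45 °C; (+)-Ipc2BOMe, −78 °C; BF3·OEt2; 1, −78 °C; NaOH, H2O2
Reagents that add atoms: none
Why: Brown crotylboration through a closed chair transition state, in which the E crotyl geometry should give the anti C1–O/C10–Me pair and the isopinocampheyl groups should select the aldehyde face leading to the 2R,3R alcohol.

Step 2
Reactants: 4 (2R,3R)-1-(tert-butyldimethylsilyloxy)-3-methylpent-4-en-2-ol
Product: 5 tert-butyl{[(2R,3R)-2-methoxy-3-methylpent-4-en-1-yl]oxy}dimethylsilane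
Conditions: Me3OBF4, 1,8-bis(dimethylamino)naphthalene, CH2Cl2, 0 °C → rt
Reagents that add atoms: trimethyloxonium tetrafluoroborate, C[O+](C)C.F[B-](F)(F)F
Why: O-methylation of the neutral alcohol by the oxonium salt forms no alkoxide, so the neighbouring primary silyl ether should not migrate.

Step 3
Reactants: 5 tert-butyl{[(2R,3R)-2-methoxy-3-methylpent-4-en-1-yl]oxy}dimethylsilane
Product: 6 (2S,3R)-4-(tert-butyldimethylsilyloxy)-3-methoxy-2-methylbutanal
Conditions: O3, CH2Cl2, −78 °C; PPh3
Reagents that add atoms: ozone, [O-][O+]=O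
Why: Ozonolysis with reductive work-up should cleave the only alkene to the C9 aldehyde under neutral conditions that leave the α-stereocentre alone.

Step 4
Reactants: 6 (2S,3R)-4-(tert-butyldimethylsilyloxy)-3-methoxy-2-methylbutanal
Product: 7 2-[(2S,3R)-4-(tert-butyldimethylsilyloxy)-3-methoxybutan-2-yl]-1,3-dithiane
Conditions: HS(CH2)3SH, MgBr2·OEt2, Et2O, 0 °C → rt
Reagents that add atoms: propane-1,3-dithiol, SCCCS
Why: Lewis-acid-promoted dithioacetalisation of the aldehyde, with a promoter mild enough to spare the primary silyl ether, masks C9 at the ketone level while it is still unhindered.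

Step 5
Reactants: 7 2-[(2S,3R)-4-(tert-butyldimethylsilyloxy)-3-methoxybutan-2-yl]-1,3-dithiane
Product: 9 2-[(2S,3R)-4-(tert-butyldimethylsilyloxy)-3-methoxybutan-2-yl]-1,3-dithiane-2-carbaldehyde, via 2-lithiodithiane 8 (not isolated)
Conditions: t-BuLi, THF–HMPA (10:1), −78 °C; DMF, −78 → 0 °C
Reagents that add atoms: N,N-dimethylformamide, CN(C)C=O
Why: Corey–Seebach umpolung, in which formylation of the 2-lithio-1,3-dithiane should make C9 a quaternary masked ketone and deliver C8 as a non-enolisable aldehyde.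

Step 6
Reactants: 10 4-tert-butoxy-4-oxobutanoic acid; 11 (R)-4-benzyloxazolidin-2-one
Product: 13 tert-butyl 4-[(R)-4-benzyl-2-oxooxazolidin-3-yl]-4-oxobutanoate, via mixed pivalic anhydride 12 (not isolated)
Conditions: t-BuCOCl, Et3N, THF, −20 °C; LiCl, 11, −20 °C → rt
Reagents that add atoms: none
Why: N-acylation of the Evans auxiliary through the mixed pivalic anhydride, a standard route to acyl oxazolidinones.

Step 7
Reactants: 13 tert-butyl 4-[(R)-4-benzyl-2-oxooxazolidin-3-yl]-4-oxobutanoate; 9 dithiane aldehyde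
Product: 15 tert-butyl (3R,4R)-3-[(R)-4-benzyl-2-oxooxazolidine-3-carbonyl]-4-hydroxy-4-{2-[(2S,3R)-4-(tert-butyldimethylsilyloxy)-3-methoxybutan-2-yl]-1,3-dithian-2-yl}butanoate, via (Z)-boron enolate 14 (not isolated)
Conditions: Bu2BOTf, i-Pr2NEt, CH2Cl2, −78 → 0 °C; 9, −78 → 0 °C; MeOH–pH 7 buffer, non-oxidative work-up
Reagents that add atoms: none
Why: Evans syn aldol, in which the (Z)-boron enolate should react through a Zimmerman–Traxler chair on the face away from the benzyl group of the (R)-auxiliary and so set C7 and C8 by reagent control, while the tert-butyl ester should keep the new C8 hydroxyl from lactonising.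

Step 8
Reactants: 15 syn-aldol adduct
Product: 16 tert-butyl (3R,4R)-4-hydroxy-3-[methoxy(methyl)carbamoyl]-4-{2-[(2S,3R)-4-(tert-butyldimethylsilyloxy)-3-methoxybutan-2-yl]-1,3-dithian-2-yl}butanoate
Conditions: MeNH(OMe)·HCl, AlMe3, CH2Cl2, −20 → 0 °C
Reagents that add atoms: N,O-dimethylhydroxylamine hydrochloride, CNOC.Cl
Why: Aluminium-amide transamidation of a β-hydroxy imide to the Weinreb amide is assisted by the free C8 hydroxyl, and the hindered tert-butyl ester should not react.

Step 9
Reactants: 16 β-hydroxy Weinreb amide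
Product: 17 C8 tert-butyldimethylsilyl ether of 16
Conditions: TBSOTf, 2,6-lutidine, CH2Cl2, 0 °C → rt
Reagents that add atoms: tert-butyldimethylsilyl triflate, CC(C)(C)[Si](C)(C)OS(=O)(=O)C(F)(F)F
Why: Silyl triflate silylation is the standard way to protect a hindered secondary alcohol that resists the chloride.

Step 10
Reactants: 18 prop-2-yn-1-ol
Product: 20 (E)-3-iodo-2-methylprop-2-en-1-ol, via (E)-alkenylalane 19 (not isolated)
Conditions: AlMe3, Cp2ZrCl2, CH2Cl2, 0 °C → rt; I2, THF, −30 → 0 °C
Reagents that add atoms: trimethylaluminium, C[Al](C)C; iodine, II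
Why: Negishi carboalumination adds methyl and aluminium syn across the alkyne with methyl on the internal carbon, and iodinolysis with retention should give the E iodoalkene that becomes C5–C4(Me)–C3.

Step 11
Reactants: 20 (E)-3-iodo-2-methylprop-2-en-1-ol
Product: 21 tert-butyl{[(E)-3-iodo-2-methylallyl]oxy}dimethylsilane
Conditions: TBSCl, imidazole, CH2Cl2, rt
Reagents that add atoms: tert-butyldimethylsilyl chloride, CC(C)(C)[Si](C)(C)Cl
Why: Routine silylation of a primary allylic alcohol.

Step 12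
Reactants: 21 tert-butyl{[(E)-3-iodo-2-methylallyl]oxy}dimethylsilane; 17 silylated Weinreb amide
Product: 23 E enone (C6 ketone; C7 R; C8 R), via (E)-vinyllithium 22 (not isolated)
Conditions: 21, t-BuLi (2 equiv), Et2O, −78 °C; 17, THF, −78 → −40 °C
Reagents that add atoms: none
Why: Iodine–lithium exchange keeps the alkene geometry and acylation of the vinyllithium by the Weinreb amide should stop at the ketone through the chelated tetrahedral adduct, the tert-butyl ester being inert at −78 °C.

Step 13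
Reactants: 23 E enone
Product: 25 cis-4,5-disubstituted γ-lactone (6S,7S,8R), via C6 allylic alcohol tert-butyl ester 24 (not isolated)
Conditions: LiBH(s-Bu)3, THF, −78 °C; AcOH quench at −78 °C; PPTS, PhMe, 80 °C
Reagents that add atoms: none
Why: Felkin–Anh 1,2-reduction of the β,β-disubstituted enone by a bulky hydride should add anti to the large C8 branch on C7 (supported by the 1,3-anti preference of the β-silyloxy group) and give the C6 alcohol anti to C11, which mild acid should then lactonise onto the tert-butyl ester.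

Step 14
Reactants: 25 cis γ-lactone
Product: 27 C11-methyl lactone (6S,7S,8R,11S), via lactone lithium enolate 26 (not isolated)
Conditions: LiN(i-Pr)2, THF, −78 °C; MeI, −78 °C
Reagents that add atoms: iodomethane, CI
Why: Alkylation of a γ-lactone enolate should occur on the face opposite the C7 and C6 substituents, giving the 3,4-trans lactone and setting C11.

Step 15
Reactants: 27 C11-methyl lactone
Product: 28 C2,C3-diol (C8 silyl ether kept)
Conditions: HF·pyridine, pyridine, THF, 0 °C
Reagents that add atoms: none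
Why: Buffered fluoride should cleave the two primary silyl ethers selectively, since the secondary C8 ether beside the quaternary dithiane carbon reacts far more slowly.

Step 16
Reactants: 28 C2,C3-diol
Product: 29 C2,C3-diiodide
Conditions: I2, PPh3, imidazole, CH2Cl2, 0 °C, dark; used at once
Reagents that add atoms: iodine, II
Why: Appel-type iodination converts both primary alcohols by SN2 displacement of their oxyphosphonium groups without touching the E alkene.

Step 17
Reactants: 29 C2,C3-diiodide; 30 sodium benzenesulfinate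
Product: 31 seco C3 phenyl sulfone C2 iodide (1R,6S,7S,8R,10S,11S)
Conditions: 30 (1.05 equiv), DMF, 0 °C
Reagents that add atoms: none
Why: S-alkylation of sulfinate should take place only at the allylic iodide, which is far more reactive in SN2 than the β-methoxy primary iodide, so one equivalent at 0 °C leaves C2–I in place.

Step 18
Reactants: 31 seco C3 phenyl sulfone C2 iodide
Product: 33 ten-membered C3 phenyl sulfone (1S,6S,7S,8R,10S,11S; both C3 epimers), via C3-lithiated sulfone 32 (not isolated)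
Conditions: LiN(SiMe3)2 (1.05 equiv), THF, 0.002 M, −78 → −20 °C
Reagents that add atoms: none
Why: The amide base should remove a proton from the allylic sulfonyl CH2 at C3, the most acidic and most accessible C–H (the lactone C11–H is a hindered methine and roughly three pK units weaker, and C9 carries no hydrogen), and the lithiated sulfone then displaces the primary C2 iodide in an intramolecular SN2 reaction. The closest known reaction type is the macrocyclisation of sulfone- or sulfide-stabilised allyl anions onto primary halides used for ten- to fourteen-membered terpenoid rings. The ten-membered ring closes in the 10-exo-tet mode, helped by the cis-fused γ-lactone as a turn, the rigid E alkene and the spiro dithiane, while high dilution should suppress oligomers. The only new stereocentre, C3, is not controlled and need not be, because step 19 removes it. The step needs α- over γ-alkylation (usual for lithiated allyl sulfones in THF, and γ-attack would require an eight-membered ring), retention of the E geometry, and no expulsion of the C6 carboxylate from the delocalised anion, which is why a lithium counter-ion, THF without polar additives and temperatures below −20 °C are chosen.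

Step 19
Reactants: 33 ten-membered C3 phenyl sulfone
Product: 36 desulfonylated ten-membered lactone (1S,6S,7S,8R,10S,11S), via ring-opened lithium carboxylate 34 (not isolated), via desulfonylated hydroxy acid 35 (not isolated)
Conditions: LiOH, THF–H2O, 0 °C; concentrate, dry (PhMe azeotrope); PdCl2(dppp) (cat.), LiBHEt3, THF, 0 °C; 1 M HCl to pH 3, rt
Reagents that add atoms: none
Why: Saponification turns the allylic lactone into a carboxylate and a C6 hydroxyl that zerovalent palladium does not ionise and LiBHEt3 does not reduce, so the palladium-catalysed hydride substitution of the allylic sulfone should deliver hydride to the less hindered C3 end of the π-allyl and keep the E C4=C5 alkene, and acidification re-closes the cis γ-lactone.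

Step 20
Reactants: 36 desulfonylated ten-membered lactone
Product: 37 C9 ketone with C8 silyl ether
Conditions: PhI(OCOCF3)2, MeCN–H2O (9:1), 0 °C
Reagents that add atoms: water, O
Why: Oxidative dethioacetalisation with a hypervalent iodine reagent activates sulfur and hydrolyses the dithiane under nearly neutral conditions that the alkene, lactone and silyl ether should tolerate.

Step 21
Reactants: 37 C9 ketone with C8 silyl ether
Product: 38 C8 alcohol (1S,6S,7R,8R,10S,11S)
Conditions: aq. HF (48%), MeCN, 0 °C → rt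
Reagents that add atoms: none
Why: Acidic fluoride desilylation of the α-silyloxy ketone avoids the basic conditions that could eliminate the β-methoxy group or epimerise C8 and C10.

Step 22
Reactants: 39 (E)-2-methylbut-2-en-1-ol
Product: 40 [(2R,3R)-2,3-dimethyloxiran-2-yl]methanol
Conditions: Ti(Oi-Pr)4 (cat.), D-(−)-diethyl tartrate (cat.), t-BuOOH, 4 Å MS, CH2Cl2, −20 °C
Reagents that add atoms: tert-butyl hydroperoxide, CC(C)(C)OO
Why: Sharpless asymmetric epoxidation with D-(−)-tartrate should deliver oxygen to the face giving the 2R,3R epoxide, and the E alkene fixes the cis relation of the two methyl groups.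

Step 23
Reactants: 40 [(2R,3R)-2,3-dimethyloxiran-2-yl]methanol
Product: 41 (2S,3R)-2,3-dimethyloxirane-2-carboxylic acid
Conditions: RuCl3 (cat.), NaIO4, MeCN–EtOAc–H2O, rt
Reagents that add atoms: sodium periodate, [Na+].[O-]I(=O)(=O)=O; water, O
Why: Ruthenium tetroxide oxidation of a 2,3-epoxy alcohol to the glycidic acid leaves both epoxide stereocentres untouched (the descriptor at C2 changes only through the priority rules).

Step 24
Reactants: 41 (2S,3R)-2,3-dimethyloxirane-2-carboxylic acid; 38 C8 alcohol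
Product: 43 CNP0145898.1, via mixed trichlorobenzoic anhydride 42 (not isolated)
Conditions: 41, 2,4,6-Cl3C6H2COCl, Et3N, PhMe, rt; 38, DMAP, 0 °C → rt
Reagents that add atoms: none
Why: Yamaguchi esterification, in which DMAP attacks the less hindered epoxy-acyl carbonyl of the mixed anhydride and the acylpyridinium acylates the C8 hydroxyl without forming a stereocentre.

Compound list
1 | (tert-butyldimethylsilyloxy)acetaldehyde | O=CCO[Si](C)(C)C(C)(C)C | starting material
2 | trans-2-butene | C/C=C/C | starting material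
3 | (E)-crotylbis(isopinocampheyl)borane, Ipc groups of the (−)-α-pinene series | C/C=C/CB([C@H]1C[C@H]2C[C@@H]([C@@H]1C)C2(C)C)[C@H]1C[C@H]2C[C@@H]([C@@H]1C)C2(C)C | intermediate (not isolated)
4 | (2R,3R)-1-(tert-butyldimethylsilyloxy)-3-methylpent-4-en-2-ol | C=C[C@@H](C)[C@@H](O)CO[Si](C)(C)C(C)(C)C | intermediate
5 | tert-butyl{[(2R,3R)-2-methoxy-3-methylpent-4-en-1-yl]oxy}dimethylsilane | C=C[C@@H](C)[C@@H](OC)CO[Si](C)(C)C(C)(C)C | intermediate
6 | (2S,3R)-4-(tert-butyldimethylsilyloxy)-3-methoxy-2-methylbutanal | O=C[C@@H](C)[C@@H](OC)CO[Si](C)(C)C(C)(C)C | intermediate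
7 | 2-[(2S,3R)-4-(tert-butyldimethylsilyloxy)-3-methoxybutan-2-yl]-1,3-dithiane | S1CCCSC1[C@@H](C)[C@@H](OC)CO[Si](C)(C)C(C)(C)C | intermediate
8 | 2-lithio derivative of 7 | [Li]C1(SCCCS1)[C@@H](C)[C@@H](OC)CO[Si](C)(C)C(C)(C)C | intermediate (not isolated)
9 | 2-[(2S,3R)-4-(tert-butyldimethylsilyloxy)-3-methoxybutan-2-yl]-1,3-dithiane-2-carbaldehyde | O=CC1(SCCCS1)[C@@H](C)[C@@H](OC)CO[Si](C)(C)C(C)(C)C | intermediate
10 | 4-tert-butoxy-4-oxobutanoic acid | CC(C)(C)OC(=O)CCC(=O)O | starting material
11 | (R)-4-benzyloxazolidin-2-one | O=C1N[C@H](Cc2ccccc2)CO1 | starting material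
12 | mixed pivalic anhydride of 10 | CC(C)(C)OC(=O)CCC(=O)OC(=O)C(C)(C)C | intermediate (not isolated)
13 | tert-butyl 4-[(R)-4-benzyl-2-oxooxazolidin-3-yl]-4-oxobutanoate | CC(C)(C)OC(=O)CCC(=O)N1[C@H](Cc2ccccc2)COC1=O | intermediate
14 | (Z)-dibutylboron enolate of 13 | CC(C)(C)OC(=O)C/C=C(\OB(CCCC)CCCC)N1[C@H](Cc2ccccc2)COC1=O | intermediate (not isolated)
15 | syn-aldol adduct, C7 R, C8 R | CC(C)(C)OC(=O)C[C@@H](C(=O)N1[C@H](Cc2ccccc2)COC1=O)[C@@H](O)C1(SCCCS1)[C@@H](C)[C@@H](OC)CO[Si](C)(C)C(C)(C)C | intermediate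
16 | C6 Weinreb amide with free C8 hydroxyl | CC(C)(C)OC(=O)C[C@@H](C(=O)N(C)OC)[C@@H](O)C1(SCCCS1)[C@@H](C)[C@@H](OC)CO[Si](C)(C)C(C)(C)C | intermediate
17 | C6 Weinreb amide, C8 silyl ether | CC(C)(C)OC(=O)C[C@@H](C(=O)N(C)OC)[C@@H](O[Si](C)(C)C(C)(C)C)C1(SCCCS1)[C@@H](C)[C@@H](OC)CO[Si](C)(C)C(C)(C)C | intermediate
18 | prop-2-yn-1-ol | C#CCO | starting material
19 | (E)-alkenylalane from carboalumination | C[Al](C)/C=C(\C)CO[Al](C)C | intermediate (not isolated)
20 | (E)-3-iodo-2-methylprop-2-en-1-ol | OC/C(C)=C/I | intermediate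
21 | tert-butyl{[(E)-3-iodo-2-methylallyl]oxy}dimethylsilane | CC(C)(C)[Si](C)(C)OC/C(C)=C/I | intermediate
22 | (E)-3-(tert-butyldimethylsilyloxy)-2-methylprop-1-enyllithium | CC(C)(C)[Si](C)(C)OC/C(C)=C/[Li] | intermediate (not isolated)
23 | E enone, C6 ketone, C7 R, C8 R | CC(C)(C)OC(=O)C[C@@H](C(=O)/C=C(\C)CO[Si](C)(C)C(C)(C)C)[C@@H](O[Si](C)(C)C(C)(C)C)C1(SCCCS1)[C@@H](C)[C@@H](OC)CO[Si](C)(C)C(C)(C)C | intermediate
24 | C6 allylic alcohol tert-butyl ester, 6S,7S,8R | CC(C)(C)OC(=O)C[C@@H]([C@@H](O)/C=C(\C)CO[Si](C)(C)C(C)(C)C)[C@@H](O[Si](C)(C)C(C)(C)C)C1(SCCCS1)[C@@H](C)[C@@H](OC)CO[Si](C)(C)C(C)(C)C | intermediate (not isolated)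
25 | cis γ-lactone, 6S,7S,8R | CC(C)(C)[Si](C)(C)OC/C(C)=C/[C@@H]1OC(=O)C[C@@H]1[C@@H](O[Si](C)(C)C(C)(C)C)C1(SCCCS1)[C@@H](C)[C@@H](OC)CO[Si](C)(C)C(C)(C)C | intermediate
26 | lithium enolate of 25 | CC(C)(C)[Si](C)(C)OC/C(C)=C/[C@@H]1OC(O[Li])=C[C@@H]1[C@@H](O[Si](C)(C)C(C)(C)C)C1(SCCCS1)[C@@H](C)[C@@H](OC)CO[Si](C)(C)C(C)(C)C | intermediate (not isolated)
27 | C11-methyl lactone, 6S,7S,8R,11S | CC(C)(C)[Si](C)(C)OC/C(C)=C/[C@@H]1OC(=O)[C@@H](C)[C@@H]1[C@@H](O[Si](C)(C)C(C)(C)C)C1(SCCCS1)[C@@H](C)[C@@H](OC)CO[Si](C)(C)C(C)(C)C | intermediate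
28 | C2,C3-diol | OC/C(C)=C/[C@@H]1OC(=O)[C@@H](C)[C@@H]1[C@@H](O[Si](C)(C)C(C)(C)C)C1(SCCCS1)[C@@H](C)[C@@H](OC)CO | intermediate
29 | C2,C3-diiodide | IC/C(C)=C/[C@@H]1OC(=O)[C@@H](C)[C@@H]1[C@@H](O[Si](C)(C)C(C)(C)C)C1(SCCCS1)[C@@H](C)[C@@H](OC)CI | intermediate
30 | sodium benzenesulfinate | [Na+].[O-]S(=O)c1ccccc1 | starting material
31 | seco C3 phenyl sulfone, C2 iodide, C8 silyl ether, C9 dithiane (1R,6S,7S,8R,10S,11S) | O=S(=O)(c1ccccc1)C/C(C)=C/[C@@H]1OC(=O)[C@@H](C)[C@@H]1[C@@H](O[Si](C)(C)C(C)(C)C)C1(SCCCS1)[C@@H](C)[C@@H](OC)CI | intermediate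
32 | C3-lithiated sulfone of 31 | O=S(=O)(c1ccccc1)C([Li])/C(C)=C/[C@@H]1OC(=O)[C@@H](C)[C@@H]1[C@@H](O[Si](C)(C)C(C)(C)C)C1(SCCCS1)[C@@H](C)[C@@H](OC)CI | intermediate (not isolated)
33 | ten-membered C3 phenyl sulfone, C9 dithiane (1S,6S,7S,8R,10S,11S; C3 epimers) | CO[C@H]1CC(S(=O)(=O)c2ccccc2)/C(C)=C/[C@@H]2OC(=O)[C@@H](C)[C@@H]2[C@@H](O[Si](C)(C)C(C)(C)C)C2(SCCCS2)[C@H]1C | intermediate
34 | ring-opened lithium carboxylate of 33 with free C6 hydroxyl | CO[C@H]1CC(S(=O)(=O)c2ccccc2)/C(C)=C/[C@H](O)[C@H]([C@H](C)C(=O)O[Li])[C@@H](O[Si](C)(C)C(C)(C)C)C2(SCCCS2)[C@H]1C | intermediate (not isolated)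
35 | desulfonylated C6-hydroxy C12 acid | CO[C@H]1CC/C(C)=C/[C@H](O)[C@H]([C@H](C)C(=O)O)[C@@H](O[Si](C)(C)C(C)(C)C)C2(SCCCS2)[C@H]1C | intermediate (not isolated)
36 | desulfonylated ten-membered lactone, C9 dithiane (1S,6S,7S,8R,10S,11S) | CO[C@H]1CC/C(C)=C/[C@@H]2OC(=O)[C@@H](C)[C@@H]2[C@@H](O[Si](C)(C)C(C)(C)C)C2(SCCCS2)[C@H]1C | intermediate
37 | C9 ketone, C8 silyl ether | CO[C@H]1CC/C(C)=C/[C@@H]2OC(=O)[C@@H](C)[C@@H]2[C@@H](O[Si](C)(C)C(C)(C)C)C(=O)[C@H]1C | intermediate
38 | C8 alcohol, C9 ketone (1S,6S,7R,8R,10S,11S) | CO[C@H]1CC/C(C)=C/[C@@H]2OC(=O)[C@@H](C)[C@@H]2[C@@H](O)C(=O)[C@H]1C | intermediate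
39 | (E)-2-methylbut-2-en-1-ol | C/C=C(\C)CO | starting material
40 | [(2R,3R)-2,3-dimethyloxiran-2-yl]methanol | OC[C@@]1(C)O[C@@H]1C | intermediate
41 | (2S,3R)-2,3-dimethyloxirane-2-carboxylic acid | OC(=O)[C@@]1(C)O[C@@H]1C | intermediate
42 | mixed anhydride of 41 with 2,4,6-trichlorobenzoic acid | O=C(OC(=O)[C@@]1(C)O[C@@H]1C)c1c(Cl)cc(Cl)cc1Cl | intermediate (not isolated)
43 | CNP0145898.1 (1S,6S,7S,8R,10S,11S; ester 2S,3R) | CO[C@H]1CC/C(C)=C/[C@@H]2OC(=O)[C@@H](C)[C@@H]2[C@@H](OC(=O)[C@@]2(C)O[C@@H]2C)C(=O)[C@H]1C | target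

Total step count: 24. Longest linear sequence: 19 steps (steps 1–5, 7–9, 12–21, 24).

Steps most likely to fail

Step 18. The delocalised C3–C5 anion may expel the C6 carboxylate (a vinylogous elimination that opens the lactone to a dienyl sulfone), proton transfer may give the lactone enolate and scramble C11, and slow substitution at the β-methoxy iodide may let intermolecular alkylation win. The fallback masks the lactone at the lactol level, which removes both the leaving group and the acidic C11–H. It sets out from 31: DIBAL-H (CH2Cl2, −78 °C) should give the lactol F1, and MeOH with PPTS its methyl acetal F2. LiN(SiMe3)2 in dilute THF (now up to 0 °C) should close the ring to the ten-membered sulfone acetal F3. PdCl2(dppp) with LiBHEt3 should give the desulfonylated acetal F4, since no ester is left to reduce. Aqueous AcOH–THF should give the lactol F5, and Dess–Martin periodinane with pyridine in dry CH2Cl2 returns to the route at 36.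

Step 19. The palladium cycle may stall on the sparingly soluble dilithium hydroxy-carboxylate, and acid-mediated re-closure may be incomplete or ionise the allylic C6 alcohol. Hydride delivery to C5 instead of C3 is the selectivity issue that any π-allyl route keeps. The fallback uses no hydrolytic opening and no acidic re-closure, but lets the hydride consume the lactone on purpose. It sets out from 33: excess LiBHEt3 (THF, 0 °C) should reduce the lactone to the soluble C6,C12-diol sulfone F6. Adding PdCl2(dppp) and more LiBHEt3 should then give the desulfonylated diol F7. Oxidative lactonisation of the 1,4-diol with TEMPO and PhI(OAc)2 (primary alcohol to aldehyde, lactol, lactone) returns to the route at 36.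

Step 13. Open-chain 1,2-induction may give poor facial selectivity in the hydride addition, and the tert-butyl ester may lactonise sluggishly. The fallback sets C6 by hydroxyl-directed, intramolecular hydride delivery. It sets out from 16: excess vinyllithium 22 should give the β-hydroxy enone F8. Me4NBH(OAc)3 in MeCN–AcOH at −30 °C (Evans–Saksena reduction) should give the anti-1,3-diol F9. PPTS in warm toluene should close the less hindered allylic C6 hydroxyl onto the ester to give the C8-hydroxy lactone F10, and TBSOTf with 2,6-lutidine returns to the route at 25.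

Further compounds
F1 | step 18 | lactol of 31 (C12 hemiacetal, both anomers) | O=S(=O)(c1ccccc1)C/C(C)=C/[C@@H]1OC(O)[C@@H](C)[C@@H]1[C@@H](O[Si](C)(C)C(C)(C)C)C1(SCCCS1)[C@@H](C)[C@@H](OC)CI
F2 | step 18 | methyl acetal of F1 | O=S(=O)(c1ccccc1)C/C(C)=C/[C@@H]1OC(OC)[C@@H](C)[C@@H]1[C@@H](O[Si](C)(C)C(C)(C)C)C1(SCCCS1)[C@@H](C)[C@@H](OC)CI
F3 | step 18 | ten-membered C3 sulfone methyl acetal | CO[C@H]1CC(S(=O)(=O)c2ccccc2)/C(C)=C/[C@@H]2OC(OC)[C@@H](C)[C@@H]2[C@@H](O[Si](C)(C)C(C)(C)C)C2(SCCCS2)[C@H]1C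
F4 | step 18 | desulfonylated ten-membered methyl acetal | CO[C@H]1CC/C(C)=C/[C@@H]2OC(OC)[C@@H](C)[C@@H]2[C@@H](O[Si](C)(C)C(C)(C)C)C2(SCCCS2)[C@H]1C
F5 | step 18 | desulfonylated ten-membered lactol | CO[C@H]1CC/C(C)=C/[C@@H]2OC(O)[C@@H](C)[C@@H]2[C@@H](O[Si](C)(C)C(C)(C)C)C2(SCCCS2)[C@H]1C
F6 | step 19 | C6,C12-diol C3 sulfone | CO[C@H]1CC(S(=O)(=O)c2ccccc2)/C(C)=C/[C@H](O)[C@H]([C@H](C)CO)[C@@H](O[Si](C)(C)C(C)(C)C)C2(SCCCS2)[C@H]1C
F7 | step 19 | desulfonylated C6,C12-diol | CO[C@H]1CC/C(C)=C/[C@H](O)[C@H]([C@H](C)CO)[C@@H](O[Si](C)(C)C(C)(C)C)C2(SCCCS2)[C@H]1C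
F8 | step 13 | β-hydroxy E enone (free C8 hydroxyl) | CC(C)(C)OC(=O)C[C@@H](C(=O)/C=C(\C)CO[Si](C)(C)C(C)(C)C)[C@@H](O)C1(SCCCS1)[C@@H](C)[C@@H](OC)CO[Si](C)(C)C(C)(C)C
F9 | step 13 | anti-1,3-diol tert-butyl ester | CC(C)(C)OC(=O)C[C@@H]([C@@H](O)/C=C(\C)CO[Si](C)(C)C(C)(C)C)[C@@H](O)C1(SCCCS1)[C@@H](C)[C@@H](OC)CO[Si](C)(C)C(C)(C)C
F10 | step 13 | cis γ-lactone with free C8 hydroxyl | CC(C)(C)[Si](C)(C)OC/C(C)=C/[C@@H]1OC(=O)C[C@@H]1[C@@H](O)C1(SCCCS1)[C@@H](C)[C@@H](OC)CO[Si](C)(C)C(C)(C)C
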